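The constants wanted are two, a first-order slope and a lag, and the blue run holds both.

- blue: Z 1.5 M; D 200 mM (held); run made earlier
- flask: Z 3.0 M; D 200 mM (held); time 80 min

blue run (percent of the Z charged)

| time / min | G / % | Z / % |
|---|---|---|
| 3.00 | 2.6 | 97.1 |
| 6.00 | 6.7 | 93.8 |
| 10.0 | 11.3 | 88.7 |
| 15.0 | 16.7 | 83.1 |
| 20.0 | 23.0 | 77.2 |
| 25.0 | 27.9 | 72.3 |

(standard deviation of a reading: 0.3 percentage points)

- the numbers in the tables scatter by 0.3 percentage points (one standard deviation)
- at the start none of D is in solution

1. how much G there is at 80 min, in percent of the Z charged
2. the change that raises the amount of G at 80 min, in percent of the Z charged most ("none" if none brings more than 2 percentage points) (dusk / summer / none)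
3. amount of G at 80 min, in percent of the Z charged, after dusk

- dusk: doubling the saturation concentration of D, all else as stated
- summer: doubling the transfer coefficient of D, all else as stated

Between 10.0 min and 25.0 min the blue Z readings give a first-order slope of 0.0136 min⁻¹. Traced back, that line meets the full charge at 1.20 min, a lag read as the time dissolved D takes to build up from nothing. This lag is far shorter than the run, so the dissolved level is taken as settled and Z as pseudo-first-order, which gives 65.8% G in the flask.

The weak link is that level under the larger charge. The lag implies a turnover of dissolved D of 0.832 min⁻¹. With the level guessed at half of saturation, the blue charge of Z adds a pull of 0.204 min⁻¹. The flask's extra Z adds that pull again, so its slope starts near 0.0109 min⁻¹, and it climbs back towards 0.0136 min⁻¹ as Z falls below the blue charge. The mean of the two, the run-averaged pseudo-first-order constant 0.0123 min⁻¹, gives 62.0% G, and that is the committed number.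

Dusk, which doubles the saturation concentration of D, is reckoned here to double the level, and so the constant, giving about 85.6% G. Summer, which doubles the transfer coefficient of D, lifts a level at half of saturation by a factor of 1.33 if the loss of dissolved D stays first order, less than the factor of 2 reckoned for dusk, so dusk is the choice.

The forecast says 45%, dusk and 88%, holding that the flask “has the same absolute rate”.

The flask gives 62.5%, and dusk is best, with 20 percentage points against 11 points for summer, reaching 82.5%.

    Z + Q → G (k = 0.150 M⁻¹ min⁻¹)
    2 Q → J (k = 1.50 M⁻¹ min⁻¹)
    D ⇌ Q, rate k3*(csat - [Q]) (kL = 0.380 min⁻¹)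

In the flask Q, the dissolved D, stood at 37.2% of saturation at 8.00 min and 41.4% at 40.0 min. At 160 min, 0.0123 min⁻¹ gives 85.8% G in this flask, which holds 88.5%. For the same flask read at 30 min, 0.0123 min⁻¹ gives 29.8% G, and that flask holds 28.4%.

The readings are calculated for substances that don't exist; the scatter is artificial.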